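(All runs come from a simulation for an exercise; the scatter is artificial.)

No constants are given for this flask, so we balance the reagent charged in the smaller amount, the protic impurity, and ask what it costs the solid substrate.

the same everywhere: solid substrate 10 mM; enzyme 7.3 × 10⁻⁴ mol%

| run | protic impurity | remark | time |
|---|---|---|---|
| alder | 2.8 mM | run made earlier |  |
| ash | 4.4 mM | run made earlier |  |
| flask | 2.00 mM |  | 40 min |

| run | time / min | product / % |
|---|---|---|
| alder | 2.50 | 5.0 |
| alder | 8.00 | 22.7 |
| alder | 15.0 | 51.2 |
| alder | 20.0 | 64.6 |
| alder | 30.0 | 73.2 |
| alder | 40.0 | 74.5 |
| ash | 2.50 | 5.2 |
| ash | 8.00 | 26.3 |
| ash | 15.0 | 49.7 |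
| ash | 20.0 | 58.1 |
| ash | 30.0 | 60.4 |
| ash | 40.0 | 60.6 |

(scatter of a reading: 1 percentage point)

- as a solid, counted per litre of solution: solid substrate
- at the start none of the solid substrate is in solution

- ochre: doubling the amount of enzyme, all else as stated
- red: doubling the dissolution coefficient of the solid substrate, all else as stated
- violet: doubling the solubility of the solid substrate, all else as stated

- how much product there is at 40 min, in percent of the solid substrate charged
- the change that raises the amount of product at 40 min, in percent of the solid substrate charged most ("none" if none brings more than 2 percentage points) (ochre / red / violet / none)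
- amount of product at 40 min, in percent of the solid substrate charged, after red

Two extreme versions of the flask can be solved in the head. In the first, the enzyme takes each dissolved molecule before the protic impurity reaches it, and product ends at 100%. In the second, the charge of protic impurity is spent, each molecule taking one of substrate, and product ends at 80.0%.

The earlier runs show how near the second version they stand. We define the toll as the substrate not found as product, in mM, per mM of protic impurity charged, so that the loss is toll × c(protic impurity)/c(solid substrate). The alder run, level at 74.5%, gives 0.911, and the ash run, at 60.6%, gives 0.895. Their mean is the toll 0.903, and our own reckoning for this flask is 81.9%.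

The forecast, which says “the impurity appears to destroy substrate nearly one-for-one”, gives 81%, somewhat lower than ours, with ochre as the best change and 80% after red.

The flask gives 79.8%; ochre is best, gaining 3.6 percentage points, and red gives 79.5%.

    starting material + enzyme ⇌ complex (K = 290 M⁻¹, k = 2.20 × 10⁶ M⁻¹ s⁻¹)
    complex ⇌ enzyme + product (K = 0.200 M, k = 190 s⁻¹)
    solid substrate ⇌ starting material, rate k3*(cs3 - [starting material]) while solid is left; crystals form when [starting material] > cs3 (solubility = 6.20 mM, k = 0.00380 s⁻¹)
    starting material + protic impurity → quenched substrate (k = 0.740 M⁻¹ s⁻¹)

With concentrations as charged, quenching alone halves the starting material in 7.8 min, a shorter time than the 11.6 min by which half of the product step's turnover is done. At 40.0 min this flask holds 18.7% quenched substrate, 1.5% of the charged solid substrate still there, solid or dissolved, and 6.3% of its protic impurity; its own toll is 1.01, and its product stands just below the 80.0% of the second version. For the neighbour flask, with 25 mM of solid substrate and 0.0800 equiv of protic impurity, the toll 0.903 gives 92.8%; the computed result is 90.7%.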